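The readings are calculated from invented constants, noise included.

A ratio of 0.00200 of E to G stands in Saturday's flask and in Friday's alike, so at 31 min the two read the same on one clock: E charged times time, over G charged.

| flask | G | E | time |
|---|---|---|---|
| Friday's | 1.00 M | 0.00200 M |  |
| Sunday's | 1.50 M | 0.00200 M |  |
| Saturday's | 3.00 M | 0.00600 M | 31 min |

| run | time / min | [J] / M |
|---|---|---|
| Friday's run | 5.2 | 0.290 |
| Friday's run | 10 | 0.404 |
| Friday's run | 16 | 0.496 |
| Friday's run | 21 | 0.566 |
| Friday's run | 26 | 0.609 |
| Friday's run | 31 | 0.654 |
| Sunday's run | 5.2 | 0.345 |
| Sunday's run | 10 | 0.484 |
| Sunday's run | 16 | 0.606 |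
| Sunday's run | 21 | 0.687 |
| Sunday's run | 26 | 0.749 |
| Sunday's run | 31 | 0.811 |

(scatter of a reading: 0.003 M)

- reaction order in [G] at the outset, round the charge of the Friday's run, defined at two percent of the G turned into J (one fixed amount of J, the same in the runs compared)
- J in the Saturday's run at 31 min, as a share of the G charged

- Overall: G -> J, with E as catalyst.
- Constant volume, constant temperature.
- What is held in complexes is read along with the free species.
- An order is taken over about fifteen percent of the charge, up and down.

If equal clock meant equal share, Saturday's flask would repeat Friday's share at 31 min, 65.4%, and you take that as the upper mark. Sunday's flask shows the drift: at 31 min it stands on the clock of Friday's flask at 20.7 min, where Friday's readings, interpolated, give 56.1% against Sunday's 54.1%. Call the power of the charge by which the share falls at equal clock the drift exponent, 0.0925, a reading that carries the scatter of J.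

For the lower mark, let the fractional loss grow in step with the added charge: 55.8%. The power law joins the two ends, and I commit to 59.1%, which is lower than the upper mark and higher than the lower one. For the order I commit to no number: Friday's first reading is already 29.0% of the charge, against the two percent at which the order is defined.

The forecast gave 63% (57% to 68%), inside the bracket and higher than my figure, and an order of 0.2 (0.08 to 0.45), with Friday's share as “the pure scaling limit”.

Saturday's flask gives 59.2% of the G charged as J at 31 min, and the order in G round Friday's charge, at two percent turned, is 0.72.

    E + G → J + E (258.0 L mol⁻¹ min⁻¹)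
    E + J ⇌ EJ, settled at all times (24.60 L mol⁻¹)
    2 G ⇌ G2, settled at all times (0.6420 L mol⁻¹)

In Saturday's flask E turned G into J throughout, while growing J held E as EJ (product inhibition) and part of the G sat as G2. Where the same J had been made, Sunday's rate of 0.26 M min⁻¹ stood 1.3 times Friday's 0.20 M min⁻¹. Saturday's share corresponds to an exponent of 0.0910. Taking 0.0925 on Sunday's flask, doubled for a share growing as the root of the clock, as Friday's nearly did, puts half of the charge at 26.2 min, and the simulated time is 26.0 min.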